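**One step.** I began from a one-step world, in which what is dosed is product at once, and asked how far these flasks stray from it.

| flask | starting material | gas phase | protic impurity | free catalyst | stray impurity | remark | time |
|---|---|---|---|---|---|---|---|
| grey | 0.68 M (fed, over 4.0 min) | 200 mM (held) | 0.12 M | 4.6 mol% | 13 mM | run made earlier; the fed solution adds 0.25 times the starting volume |  |
| ochre | 0.68 M (fed, over 4.0 min) | 200 mM (held) | 0.67 M | 4.6 mol% | 13 mM | run made earlier; the fed solution adds 0.25 times the starting volume |  |
| north-east | 0.68 M (fed, over 4.0 min) | 200 mM (held) | 0.0800 M | 4.6 mol% | 13 mM | the fed solution adds 0.25 times the starting volume | 4.0 min |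
| south | 0.68 M (fed, over 4.0 min) | 200 mM (held) | 0.150 M | 4.6 mol% | 13 mM | the fed solution adds 0.25 times the starting volume | 4.0 min |
| north-west | 0.68 M (fed, over 4.0 min) | 200 mM (held) | 0.300 M | 4.6 mol% | 13 mM | the fed solution adds 0.25 times the starting volume | 4.0 min |
| west | 0.68 M (fed, over 4.0 min) | 200 mM (held) | 0.600 M | 4.6 mol% | 13 mM | the fed solution adds 0.25 times the starting volume | 4.0 min |

| run | time / s | product / % | starting material / % |
|---|---|---|---|
| grey | 15.0 | 3 | 5 |
| grey | 40.0 | 5 | 7 |
| grey | 80.0 | 17 | 7 |
| grey | 120 | 24 | 8 |
| ochre | 30.0 | 4 | 5 |
| ochre | 60.0 | 12 | 9 |
| ochre | 90.0 | 20 | 7 |
| ochre | 120 | 23 | 4 |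

(readings scatter by 1.5 percentage points)

- charges are per starting volume, the dose included; the dosed solution carries all of it
- at the start none of the gas phase is in solution
- percentages count the whole charge, also what has not yet gone in
- a reading or a percentage of product counts all its forms, free or not
- "hardly changes" means that all values lie within two and a half points (for a concentration: within two and a half percent of the largest)
- a reading of starting material is of its free form alone

1. amount of product at the end, in percent of the starting material charged for north-east, south, north-west, west, in this order
2. the course of these numbers from the first flask to the last (rises, then falls / rises all the way / hardly changes / falls all the way / falls, then rises)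

**First link.** The dose is steady, so at 120 s half of the charge was in, yet the grey run read 24% product and the ochre run 23%. Free starting material read 8% and 4%, so 18.0% in grey and 23.0% in ochre stood in neither reading. I took the mean product per dosed share, 47.0%, as my level for the end of the dose.

**Second link.** From grey to ochre, protic impurity went from 0.176 to 0.985 of the charge, a step of 0.747 in powers of ten. At 120 s the slope of the logarithm of product against that step, read from the two runs, was −0.0247.

**Weak link.** That slope rests on a gap of 1 percentage point, smaller than the 2.1 points expected between two readings, so I made a second pair. Ochre, interpolated to 80.0 s, read 17.3% against 17% in grey, a slope of 0.0113. The mean of the two is my protic order, the powers of ten of product per power of ten of protic impurity at one time (an apparent order): −0.00673, with a scatter of about 0.0348. From north-east to west the protic impurity rises by a ratio of 7.50, so by my estimate product drops by 0.63 points, and the scatter of the slope is worth 3.2 points in that estimate. I committed to about 47.0% in all four flasks, a row that hardly changes.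

**The flasks.** The forecast gave 56%, 54%, 51% and 47%, falls all the way, in its words “I expect a modest fall, though this is uncertain.” The flasks gave 53.1%, 53.1%, 52.9% and 52.6%, so the course hardly changes, with north-east 6.1 points above my level.

    gas phase ⇌ dissolved gas, rate k1*(csat - [dissolved gas]) (kL = 8.90 min⁻¹)
    free catalyst + stray impurity → spent catalyst (k = 340 L mol⁻¹ min⁻¹)
    starting material + product ⇌ idle adduct, settled at all times (K = 71.0 L mol⁻¹)
    starting material + dissolved gas + free catalyst → free catalyst + product (k = 690 L² mol⁻² min⁻¹)
    starting material + protic impurity → quenched substrate (k = 0.0910 L mol⁻¹ min⁻¹)

**Order reused.** In north-east the step into quenched substrate made no difference to product, and at 4.00 min quenched substrate stood at 0.161% of the starting material charged there, against 1.20% in west. Carried from north-east, my order puts west at 52.4%, and west stands at 52.6%.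

The runs stem from a simulated flask with constants of no real substance; the scatter is artificial.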